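**Retrosynthetic overview**

1. Target: all-E (3R,3'R)-7,8-didehydro-7',8'-dihydro-β,β-carotene-3,3'-diol (carotenoid numbering; ring A = acetylenic end, ring B = dihydro end). Main cut: the C14'–C15' single bond, giving a C21 ring-A enyne-tetraenyl iodide (iodine on C15'), a C18 ring-B dienyne ending in C13'≡C14'–H, and one methyl group from AlMe3.
2. Enabling feature: the bond lies between C15', the end of the unbranched E-C15=C15' unit, and C14', the CH end of the trisubstituted E-olefin C13'(CH3)=C14'H. A methyl one carbon from the junction and cis to it is the imprint of a syn methylmetalation of a terminal alkyne, so one flask (AlMe3/Cp2ZrCl2, then Pd) installs methyl C20', fixes 13'E, forges C14'–C15' and completes the octaene-yne chromophore.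
3. Rings: neither cyclohexene ring is built. (4R,6R)-Actinol gives one common enol triflate carrying the C3/C3' stereocentre and the C5=C6 ring olefin; ring A is attached through an sp carbon (Sonogashira, C6–C7), ring B through an sp3 carbon (alkyl Negishi, C6'–C7').
4. Further cuts: C11=C12 (Horner–Wadsworth–Emmons) and C15=C15' (Takai) in the ring-A half; C10'–C11' (methylalumination/cross-coupling with an (E)-chloroenyne, the same reaction type as the key step) in the ring-B half.
5. End game: fragment union, then global desilylation.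

Key step: step 13

Assumption: (4R,6R)-actinol is taken as a purchasable enantiopure building block, and the cyanoallyl phosphonate, sold as an E/Z mixture, is drawn as its E isomer because its allyl anion equilibrates.

**Route**

Step 1
Reactants: 1 (4R,6R)-4-hydroxy-2,2,6-trimethylcyclohexan-1-one (actinol)
Product: 2 (4R,6R)-4-[(tert-butyldimethylsilyl)oxy]-2,2,6-trimethylcyclohexan-1-one
Conditions: TBSCl, imidazole, DMF, 23 °C
Reagents that add atoms: tert-butyldimethylsilyl chloride (TBSCl), CC(C)(C)[Si](C)(C)Cl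
Why: Imidazole-promoted O-silylation (silyl ether protection) of the only hydroxyl group is reliable on this unhindered secondary alcohol and touches neither stereocentre.

Step 2
Reactants: 2 (silylated actinol)
Product: 4 (4R)-4-[(tert-butyldimethylsilyl)oxy]-2,6,6-trimethylcyclohex-1-en-1-yl trifluoromethanesulfonate, via lithium enolate 3 (not isolated)
Conditions: LiN(i-Pr)2 (LDA), THF, −78 °C; then PhNTf2, −78 to 23 °C
Reagents that add atoms: N-phenylbis(trifluoromethanesulfonimide) (PhNTf2), O=S(=O)(N(c1ccccc1)S(=O)(=O)C(F)(F)F)C(F)(F)F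
Why: Ketone 2 has a single enolisable position, so LDA can give only the tetrasubstituted enolate 3, whose O-sulfonylation (enol triflate formation) fixes the future ring C5=C6 double bond regiospecifically; the methyl-bearing stereocentre is erased on purpose and the silyloxy-bearing centre, the future C3/C3' (R), is untouched.

Step 3
Reactants: 4 (enol triflate); 5 (2E)-3-methylpent-2-en-4-yn-1-ol
Product: 6 (2E)-5-{(4R)-4-[(tert-butyldimethylsilyl)oxy]-2,6,6-trimethylcyclohex-1-en-1-yl}-3-methylpent-2-en-4-yn-1-ol
Conditions: Pd(PPh3)4 (5 mol %), CuI (10 mol %), i-Pr2NH, DMF, 50 °C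
Reagents that add atoms: none
Why: Sonogashira coupling of an alkenyl triflate with a terminal alkyne forms the C6–C7 bond and brings in the C7≡C8 triple bond directly, the (E)-olefin of 5 (future C9=C10) and the free primary alcohol being inert under these conditions.

Step 4
Reactants: 6 (C15 enynol)
Product: 7 (2E)-5-{(4R)-4-[(tert-butyldimethylsilyl)oxy]-2,6,6-trimethylcyclohex-1-en-1-yl}-3-methylpent-2-en-4-ynal
Conditions: MnO2, CH2Cl2, 23 °C
Reagents that add atoms: none
Why: MnO2 oxidises allylic alcohols selectively to enals (allylic oxidation) under neutral conditions that leave the silyl ether, the enyne and the 9E geometry intact.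

Step 5
Reactants: 7 (C15 enynal); 8 diethyl [(2E)-3-cyano-2-methylprop-2-en-1-yl]phosphonate
Product: 10 (2E,4E,6E)-9-{(4R)-4-[(tert-butyldimethylsilyl)oxy]-2,6,6-trimethylcyclohex-1-en-1-yl}-3,7-dimethylnona-2,4,6-trien-8-ynenitrile, via lithiated phosphonate 9 (not isolated)
Conditions: 8, n-BuLi, THF/DMPU, −78 °C; then 7, −78 to 0 °C
Reagents that add atoms: none
Why: Horner–Wadsworth–Emmons olefination with the stabilised, delocalised allyl phosphonate anion should give the new C11=C12 bond E-selectively and, because the anion equilibrates, mainly the 13E nitrile, any 13Z isomer being removable by chromatography.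

Step 6
Reactants: 10 (C20 nitrile)
Product: 12 (2E,4E,6E)-9-{(4R)-4-[(tert-butyldimethylsilyl)oxy]-2,6,6-trimethylcyclohex-1-en-1-yl}-3,7-dimethylnona-2,4,6-trien-8-ynal, via N-aluminoimine 11 (not isolated)
Conditions: i-Bu2AlH, CH2Cl2, −78 °C; then H2O/SiO2, 0 °C
Reagents that add atoms: water, O
Why: i-Bu2AlH adds once to the nitrile at −78 °C to give the N-aluminoimine 11, which resists further reduction and hydrolyses on work-up to the aldehyde (partial reduction of a nitrile) without touching the silyl ether, the alkyne or the polyene geometry.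

Step 7
Reactants: 12 (C20 aldehyde)
Product: 13 tert-butyl({(1R)-4-[(3E,5E,7E,9E)-10-iodo-3,7-dimethyldeca-3,5,7,9-tetraen-1-yn-1-yl]-3,5,5-trimethylcyclohex-3-en-1-yl}oxy)dimethylsilane
Conditions: CrCl2, CHI3, THF, 0 to 23 °C, dark
Reagents that add atoms: iodoform, IC(I)I
Why: In this Takai olefination the geminal dichromium species formed from CHI3 and CrCl2 adds to the aldehyde and eliminates with iodine trans to the chain, giving the (E)-alkenyl iodide with one added carbon (C15') under non-basic conditions tolerated by the polyene, the alkyne and the silyl ether.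

Step 8
Reactants: 4 (enol triflate); 14 (4-bromobut-1-yn-1-yl)trimethylsilane
Product: 16 tert-butyldimethyl({(1R)-3,5,5-trimethyl-4-[4-(trimethylsilyl)but-3-yn-1-yl]cyclohex-3-en-1-yl}oxy)silane, via alkylzinc bromide 15 (not isolated)
Conditions: 14, Zn dust, LiCl, THF, 50 °C; then 4, Pd(dppf)Cl2 (5 mol %), THF/NMP, 60 °C
Reagents that add atoms: none
Why: LiCl-mediated zinc insertion into the primary bromide gives an alkylzinc reagent that tolerates the silylalkyne, and its Negishi sp3–sp2 cross-coupling with the enol triflate forges C6'–C7' and delivers the saturated C7'–C8' bridge at the right oxidation level, the wide-bite-angle dppf ligand favouring reductive elimination over β-hydride elimination.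

Step 9
Reactants: 16 (ring-B silylalkyne)
Product: 17 {[(1R)-4-(but-3-yn-1-yl)-3,5,5-trimethylcyclohex-3-en-1-yl]oxy}(tert-butyl)dimethylsilane
Conditions: K2CO3 (0.2 equiv), MeOH/THF, 23 °C
Reagents that add atoms: none
Why: Carbonate-catalysed methanolysis cleaves the C(sp)–Si bond (protodesilylation of an alkynylsilane) while the secondary TBS ether is stable to these mild basic conditions.

Step 10
Reactants: 18 (E)-1,2-dichloroethene; 19 ethynyltrimethylsilane
Product: 20 [(3E)-4-chlorobut-3-en-1-yn-1-yl]trimethylsilane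
Conditions: 18 (5 equiv), Pd(PPh3)4 (5 mol %), CuI (10 mol %), n-BuNH2, Et2O, 23 °C
Reagents that add atoms: none
Why: Sonogashira coupling of (E)-1,2-dichloroethene used in excess should stop after one substitution and proceeds with retention of olefin geometry, giving the (E)-chloroenyne that carries the future C11'=C12' double bond and C13'≡C14' triple bond.

Step 11
Reactants: 17 (ring-B terminal alkyne); 20 (chloroenyne)
Product: 22 tert-butyldimethyl({(1R)-3,5,5-trimethyl-4-[(3E,5E)-3-methyl-8-(trimethylsilyl)octa-3,5-dien-7-yn-1-yl]cyclohex-3-en-1-yl}oxy)silane, via alkenylalane 21 (not isolated)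
Conditions: 17, AlMe3, Cp2ZrCl2 (0.25 equiv), CH2Cl2, 23 °C; volatiles removed; then 20, ZnCl2 (0.3 equiv), Pd(t-Bu3P)2 (3 mol %), THF, 23 to 45 °C
Reagents that add atoms: trimethylaluminium, C[Al](C)C
Why: Zr-catalysed methylalumination adds methyl and aluminium syn across the terminal alkyne with methyl on the internal carbon (setting the 9'E trisubstituted olefin), and the resulting alkenylalane 21 undergoes stereoretentive Pd-catalysed Negishi-type alkenyl–alkenyl coupling with the activated alkenyl chloride 20, a rehearsal of the key step on the same chain.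

Step 12
Reactants: 22 (ring-B silyl dienyne)
Product: 23 tert-butyldimethyl({(1R)-3,5,5-trimethyl-4-[(3E,5E)-3-methylocta-3,5-dien-7-yn-1-yl]cyclohex-3-en-1-yl}oxy)silane
Conditions: K2CO3 (0.2 equiv), MeOH/THF, 23 °C
Reagents that add atoms: none
Why: The same carbonate-catalysed protodesilylation frees the terminal alkyne C13'≡C14'–H needed for the key step without affecting the TBS ether or the (E,E)-diene.

Step 13
Reactants: 23 (ring-B dienyne); 13 (ring-A iodide)
Product: 25 (3R,3'R)-3,3'-bis[(tert-butyldimethylsilyl)oxy]-7,8-didehydro-7',8'-dihydro-β,β-carotene (all-E), via alkenylalane 24 (not isolated)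
Conditions: 23, AlMe3 (2.5 equiv), Cp2ZrCl2 (0.25 equiv), ClCH2CH2Cl, 23 °C; volatiles removed in vacuo; then 13, ZnCl2 (0.3 equiv), Pd2(dba)3 (2.5 mol %), tri(2-furyl)phosphine (10 mol %), THF, 23 °C, dark
Reagents that add atoms: trimethylaluminium, C[Al](C)C
Why: Cp2ZrCl2/AlMe3 generates a methylzirconocene species that adds methyl and metal syn across the terminal alkyne of 23, methyl to the internal carbon C13' and metal to C14', and exchange to aluminium gives the (E)-alkenyldimethylalane 24 (Zr-catalysed methylalumination); after removal of excess AlMe3, zerovalent palladium inserts into the C15'–I bond of 13 with retention, the alkenyl group is passed from aluminium through zinc to palladium, and reductive elimination forges C14'–C15' (Negishi alkenyl–alkenyl coupling). The closest known reaction type is this same one-flask methylalumination/Pd- and Zn-catalysed cross-coupling of terminal enynes and dienynes with alkenyl halides. No ring is closed and no stereocentre is created; the stereochemical element set is the 13'E trisubstituted double bond, controlled by the syn addition, while 15E is carried over from 13 by stereoretentive oxidative addition and reductive elimination and the C3/C3' centres are remote and untouched. The step needs regioselectivity (methyl on C13', not C14'), secured by the terminal alkyne whose substituted carbon takes the methyl group; chemoselectivity for that alkyne over the hindered internal C7≡C8 triple bond, secured because 13 is added only after carbometalation is complete and the AlMe3 has been evaporated; and alkenyl-over-methyl transfer, secured by the faster transmetalation of the sp2 carbon. The TBS ethers keep both hydroxyl groups away from the aluminium reagents, and coupling at 23 °C in the dark should keep the octaene-yne product from isomerising.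

Step 14
Reactants: 25 (bis-silyl ether)
Product: 26 all-E (3R,3'R)-7,8-didehydro-7',8'-dihydro-β,β-carotene-3,3'-diol (CNP0178054.1)
Conditions: Bu4NF, THF, 23 °C, dark
Reagents that add atoms: none
Why: Fluoride-mediated cleavage of both secondary TBS ethers (desilylation) under neutral conditions in the dark should liberate the diol without affecting the C3/C3' stereocentres, the alkyne or the all-E polyene.

**Compound list**

1 | (4R,6R)-4-hydroxy-2,2,6-trimethylcyclohexan-1-one (actinol) | O=C1C(C)(C)C[C@H](O)C[C@H]1C | starting material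
2 | (4R,6R)-4-[(tert-butyldimethylsilyl)oxy]-2,2,6-trimethylcyclohexan-1-one | O=C1C(C)(C)C[C@H](O[Si](C)(C)C(C)(C)C)C[C@H]1C | intermediate
3 | lithium (4R)-4-[(tert-butyldimethylsilyl)oxy]-2,6,6-trimethylcyclohex-1-en-1-olate (formed in the flask) | CC1=C([O-])C(C)(C)C[C@H](O[Si](C)(C)C(C)(C)C)C1.[Li+] | intermediate
4 | (4R)-4-[(tert-butyldimethylsilyl)oxy]-2,6,6-trimethylcyclohex-1-en-1-yl trifluoromethanesulfonate | CC1=C(OS(=O)(=O)C(F)(F)F)C(C)(C)C[C@H](O[Si](C)(C)C(C)(C)C)C1 | intermediate
5 | (2E)-3-methylpent-2-en-4-yn-1-ol | C#C/C(C)=C/CO | starting material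
6 | (2E)-5-{(4R)-4-[(tert-butyldimethylsilyl)oxy]-2,6,6-trimethylcyclohex-1-en-1-yl}-3-methylpent-2-en-4-yn-1-ol | CC1=C(C#C/C(C)=C/CO)C(C)(C)C[C@H](O[Si](C)(C)C(C)(C)C)C1 | intermediate
7 | (2E)-5-{(4R)-4-[(tert-butyldimethylsilyl)oxy]-2,6,6-trimethylcyclohex-1-en-1-yl}-3-methylpent-2-en-4-ynal | CC1=C(C#C/C(C)=C/C=O)C(C)(C)C[C@H](O[Si](C)(C)C(C)(C)C)C1 | intermediate
8 | diethyl [(2E)-3-cyano-2-methylprop-2-en-1-yl]phosphonate | CCOP(=O)(OCC)C/C(C)=C/C#N | starting material
9 | lithium salt of the allyl carbanion of phosphonate 8 (formed in the flask) | [Li+].CCOP(=O)(OCC)[CH-]C(C)=CC#N | intermediate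
10 | (2E,4E,6E)-9-{(4R)-4-[(tert-butyldimethylsilyl)oxy]-2,6,6-trimethylcyclohex-1-en-1-yl}-3,7-dimethylnona-2,4,6-trien-8-ynenitrile | CC1=C(C#C/C(C)=C/C=C/C(C)=C/C#N)C(C)(C)C[C@H](O[Si](C)(C)C(C)(C)C)C1 | intermediate
11 | N-(diisobutylalumanyl)imine of aldehyde 12 (formed in the flask) | CC1=C(C#C/C(C)=C/C=C/C(C)=C/C=N[Al](CC(C)C)CC(C)C)C(C)(C)C[C@H](O[Si](C)(C)C(C)(C)C)C1 | intermediate
12 | (2E,4E,6E)-9-{(4R)-4-[(tert-butyldimethylsilyl)oxy]-2,6,6-trimethylcyclohex-1-en-1-yl}-3,7-dimethylnona-2,4,6-trien-8-ynal | CC1=C(C#C/C(C)=C/C=C/C(C)=C/C=O)C(C)(C)C[C@H](O[Si](C)(C)C(C)(C)C)C1 | intermediate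
13 | tert-butyl({(1R)-4-[(3E,5E,7E,9E)-10-iodo-3,7-dimethyldeca-3,5,7,9-tetraen-1-yn-1-yl]-3,5,5-trimethylcyclohex-3-en-1-yl}oxy)dimethylsilane | CC1=C(C#C/C(C)=C/C=C/C(C)=C/C=C/I)C(C)(C)C[C@H](O[Si](C)(C)C(C)(C)C)C1 | intermediate
14 | (4-bromobut-1-yn-1-yl)trimethylsilane | C[Si](C)(C)C#CCCBr | starting material
15 | [4-(trimethylsilyl)but-3-yn-1-yl]zinc bromide (formed in the flask) | C[Si](C)(C)C#CCC[Zn]Br | intermediate
16 | tert-butyldimethyl({(1R)-3,5,5-trimethyl-4-[4-(trimethylsilyl)but-3-yn-1-yl]cyclohex-3-en-1-yl}oxy)silane | C[Si](C)(C)C#CCCC1=C(C)C[C@@H](O[Si](C)(C)C(C)(C)C)CC1(C)C | intermediate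
17 | {[(1R)-4-(but-3-yn-1-yl)-3,5,5-trimethylcyclohex-3-en-1-yl]oxy}(tert-butyl)dimethylsilane | C#CCCC1=C(C)C[C@@H](O[Si](C)(C)C(C)(C)C)CC1(C)C | intermediate
18 | (E)-1,2-dichloroethene | Cl/C=C/Cl | starting material
19 | ethynyltrimethylsilane | C#C[Si](C)(C)C | starting material
20 | [(3E)-4-chlorobut-3-en-1-yn-1-yl]trimethylsilane | Cl/C=C/C#C[Si](C)(C)C | intermediate
21 | dimethyl[(1E)-2-methyl-4-{(4R)-4-[(tert-butyldimethylsilyl)oxy]-2,6,6-trimethylcyclohex-1-en-1-yl}but-1-en-1-yl]alumane (formed in the flask) | C[Al](C)/C=C(\C)CCC1=C(C)C[C@@H](O[Si](C)(C)C(C)(C)C)CC1(C)C | intermediate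
22 | tert-butyldimethyl({(1R)-3,5,5-trimethyl-4-[(3E,5E)-3-methyl-8-(trimethylsilyl)octa-3,5-dien-7-yn-1-yl]cyclohex-3-en-1-yl}oxy)silane | C[Si](C)(C)C#C/C=C/C=C(\C)CCC1=C(C)C[C@@H](O[Si](C)(C)C(C)(C)C)CC1(C)C | intermediate
23 | tert-butyldimethyl({(1R)-3,5,5-trimethyl-4-[(3E,5E)-3-methylocta-3,5-dien-7-yn-1-yl]cyclohex-3-en-1-yl}oxy)silane | C#C/C=C/C=C(\C)CCC1=C(C)C[C@@H](O[Si](C)(C)C(C)(C)C)CC1(C)C | intermediate
24 | dimethyl[(1E,3E,5E)-2,6-dimethyl-8-{(4R)-4-[(tert-butyldimethylsilyl)oxy]-2,6,6-trimethylcyclohex-1-en-1-yl}octa-1,3,5-trien-1-yl]alumane (formed in the flask) | C[Al](C)/C=C(C)/C=C/C=C(\C)CCC1=C(C)C[C@@H](O[Si](C)(C)C(C)(C)C)CC1(C)C | intermediate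
25 | (3R,3'R)-3,3'-bis[(tert-butyldimethylsilyl)oxy]-7,8-didehydro-7',8'-dihydro-β,β-carotene (all-E) | CC1=C(C#C/C(C)=C/C=C/C(C)=C/C=C/C=C(C)/C=C/C=C(\C)CCC2=C(C)C[C@@H](O[Si](C)(C)C(C)(C)C)CC2(C)C)C(C)(C)C[C@H](O[Si](C)(C)C(C)(C)C)C1 | intermediate
26 | all-E (3R,3'R)-7,8-didehydro-7',8'-dihydro-β,β-carotene-3,3'-diol (CNP0178054.1) | CC1=C(C#C/C(C)=C/C=C/C(C)=C/C=C/C=C(C)/C=C/C=C(\C)CCC2=C(C)C[C@@H](O)CC2(C)C)C(C)(C)C[C@H](O)C1 | target

**Step count and risks**

Total step count: 14. Longest linear sequence: 9 steps (steps 1, 2, 3, 4, 5, 6, 7, 13, 14, from actinol 1 through iodide 13 to 26).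

Three steps most likely to fail:

Step 13. Transfer of the polyenyl group from aluminium to palladium may be slow, so that methyl transfer, protodemetalation and Lewis-acid- or palladium-promoted E/Z scrambling and decomposition of the light-sensitive iodide compete. The fallback reverses the polarity and couples two isolated, neutral partners. Alane 24, generated from 23 as in step 13, is quenched with I2 (THF, −30 °C) to give the ring-B trienyl iodide F1. Aldehyde 12 is converted with Bu3SnCHBr2, CrCl2 and LiI (THF/DMF, 23 °C; Takai-type stannylolefination) into the ring-A (E)-alkenylstannane F2. Stille coupling of F1 with F2 (Pd2(dba)3, AsPh3, NMP, 23–40 °C, dark) should then give 25. The fallback sets out from 23 (through 24) and 12 and returns to the route at 25.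

Step 8. At the hindered tetrasubstituted alkenylpalladium centre, β-hydride elimination and protodemetalation of the alkyl group may outrun reductive elimination, returning reduced or unreacted material. The fallback replaces cross-coupling by carbonyl addition and dehydration. Bromide 14 is converted with Mg (THF) into the homopropargyl Grignard reagent F3, which is added to ketone 2 (THF, 0 to 40 °C) to give the tertiary alcohol F4 as a mixture of carbinol epimers. Dehydration (SOCl2, pyridine, CH2Cl2, 0 °C) should favour the more substituted ring olefin and give 16, any exocyclic isomer being separated. The fallback sets out from 2 and 14 and returns at 16.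

Step 7. E-selectivity of the iodo-olefination may be incomplete, and the pentaenyl system may lose iodine or scramble its 13E geometry under the strongly reducing chromium conditions. The fallback uses alkyne homologation and hydrometalation in place of the chromium carbenoid. Aldehyde 12 is homologated with dimethyl (1-diazo-2-oxopropyl)phosphonate and K2CO3 in MeOH (Seyferth–Gilbert homologation) to the ring-A terminal diyne F5. Cp2Zr(H)Cl (THF, 23 °C) should hydrozirconate the terminal triple bond syn and anti-Markovnikov in preference to the hindered internal C7≡C8 bond, giving the alkenylzirconocene chloride F6, and I2 (0 °C) cleaves the C–Zr bond with retention to give 13. The fallback sets out from 12 and returns at 13.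

**Further compounds**

F1 | step 13 | ring-B trienyl iodide, tert-butyl({(1R)-4-[(3E,5E,7E)-8-iodo-3,7-dimethylocta-3,5,7-trien-1-yl]-3,5,5-trimethylcyclohex-3-en-1-yl}oxy)dimethylsilane | I/C=C(C)/C=C/C=C(\C)CCC1=C(C)C[C@@H](O[Si](C)(C)C(C)(C)C)CC1(C)C
F2 | step 13 | ring-A (E)-alkenylstannane, tributyl[(1E,3E,5E,7E)-4,8-dimethyl-10-{(4R)-4-[(tert-butyldimethylsilyl)oxy]-2,6,6-trimethylcyclohex-1-en-1-yl}deca-1,3,5,7-tetraen-9-yn-1-yl]stannane | CC1=C(C#C/C(C)=C/C=C/C(C)=C/C=C/[Sn](CCCC)(CCCC)CCCC)C(C)(C)C[C@H](O[Si](C)(C)C(C)(C)C)C1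
F3 | step 8 | homopropargyl Grignard reagent, [4-(trimethylsilyl)but-3-yn-1-yl]magnesium bromide | C[Si](C)(C)C#CCC[Mg]Br
F4 | step 8 | tertiary alcohol, (4R,6R)-4-[(tert-butyldimethylsilyl)oxy]-2,2,6-trimethyl-1-[4-(trimethylsilyl)but-3-yn-1-yl]cyclohexan-1-ol (carbinol epimers) | OC1(CCC#C[Si](C)(C)C)C(C)(C)C[C@H](O[Si](C)(C)C(C)(C)C)C[C@H]1C
F5 | step 7 | ring-A terminal diyne, tert-butyl({(1R)-4-[(3E,5E,7E)-3,7-dimethyldeca-3,5,7-triene-1,9-diyn-1-yl]-3,5,5-trimethylcyclohex-3-en-1-yl}oxy)dimethylsilane | CC1=C(C#C/C(C)=C/C=C/C(C)=C/C#C)C(C)(C)C[C@H](O[Si](C)(C)C(C)(C)C)C1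
F6 | step 7 | alkenylzirconocene chloride, chlorobis(cyclopentadienyl)[(1E,3E,5E,7E)-4,8-dimethyl-10-{(4R)-4-[(tert-butyldimethylsilyl)oxy]-2,6,6-trimethylcyclohex-1-en-1-yl}deca-1,3,5,7-tetraen-9-yn-1-yl]zirconium | CC1=C(C#C/C(C)=C/C=C/C(C)=C/C=C/[Zr](Cl)(C2C=CC=C2)C3C=CC=C3)C(C)(C)C[C@H](O[Si](C)(C)C(C)(C)C)C1
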